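**Retrosynthetic overview**
1. The pyrazinone N1–H/C2=O is unmasked last from a tert-butyl lactim ether under acid, which leaves the base-labile C3–H stereocentre untouched.
2. C3 (S) is set one step earlier by asymmetric hydrogenation of an (E)-3-(pyrazinylmethylidene)oxindole; the prenyl alkene is not a substrate for that catalyst.
3. Key disconnection: the bond from the exocyclic carbon to pyrazine C6 and the oxindole C3–C3a bond are both made in one Pd(0) cyclisation/cross-coupling cascade from an N-(2-bromoaryl)propiolamide and a 6-stannylpyrazine.
4. Enabling feature: oxindole C3 carries both the arene carbon C3a and the exocyclic carbon that leads to pyrazine C6. C3 and that carbon can therefore be the two alkyne carbons of a propiolamide, and 5-exo-dig closure of the lactam ring leaves palladium on the exocyclic carbon, where C6 must be attached.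
5. Ring order: the pyrazine and benzene rings are bought; the five-membered lactam ring is the only ring formed (key step). The stannane comes from 5-bromo-3-methylpyrazin-2-amine (5 steps), the ynamide from 2-bromo-6-iodoaniline (2 steps).

Key step: step 8

Assumption: the sense of induction of the hydrogenation catalyst in step 9 cannot be predicted with certainty for this substrate, so the ligand enantiomer that leads to the (S)-product is to be used; both enantiomers are available.

**Route**

Step 1
Reactants: 1 5-bromo-3-methylpyrazin-2-amine
Product: 3 2,5-dibromo-3-methylpyrazine, via 5-bromo-3-methylpyrazine-2-diazonium bromide 2 (not isolated)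
Conditions: t-BuONO, CuBr2, MeCN, 0 °C to 60 °C
Reagents that add atoms: copper(II) bromide, Br[Cu]Br; tert-butyl nitrite (nitrogen of intermediate 2 only), CC(C)(C)ON=O
Why: Non-aqueous Sandmeyer bromination: the aminopyrazine is diazotised by the alkyl nitrite and the copper bromide delivers bromine to the pyrazinyl radical, while the existing C5–Br is not affected.

Step 2
Reactants: 3 2,5-dibromo-3-methylpyrazine
Product: 4 2-bromo-5-methoxy-3-methylpyrazine
Conditions: NaOMe (1.05 equiv), MeOH–THF, 0 °C to rt
Reagents that add atoms: sodium methoxide, C[O-].[Na+]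
Why: SNAr that should go at C5, because C2 is shielded by the C3 methyl group and attack there would place negative charge on the methyl-bearing carbon, whereas attack at C5 places it on the bromine-bearing C2.

Step 3
Reactants: 4 2-bromo-5-methoxy-3-methylpyrazine
Product: 5 2-(tert-butoxy)-5-methoxy-3-methylpyrazine
Conditions: Pd(OAc)2 (3 mol%), t-BuXPhos (6 mol%), NaOt-Bu, toluene, 90 °C
Reagents that add atoms: sodium tert-butoxide, CC(C)(C)[O-].[Na+]
Why: Pd-catalysed C–O cross-coupling of a heteroaryl bromide with tert-butoxide, which has no β-hydrogen; the bulky biaryl phosphine drives C–O reductive elimination from the electron-poor pyrazinyl–Pd despite the ortho methyl group.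

Step 4
Reactants: 5 2-(tert-butoxy)-5-methoxy-3-methylpyrazine
Product: 6 2-bromo-6-(tert-butoxy)-3-methoxy-5-methylpyrazine
Conditions: NBS (1.05 equiv), MeCN, 0 °C to rt, dark
Reagents that add atoms: N-bromosuccinimide, O=C1CCC(=O)N1Br
Why: Electrophilic aromatic bromination at the only ring C–H, which lies ortho to the methoxy group on a pyrazine made electron-rich by two alkoxy groups; polar, dark conditions disfavour radical bromination of the methyl group.

Step 5
Reactants: 6 2-bromo-6-(tert-butoxy)-3-methoxy-5-methylpyrazine
Product: 7 2-(tert-butoxy)-5-methoxy-3-methyl-6-(tributylstannyl)pyrazine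
Conditions: (Bu3Sn)2 (1.5 equiv), Pd(PPh3)4 (5 mol%), toluene, 110 °C
Reagents that add atoms: hexabutylditin, CCCC[Sn](CCCC)(CCCC)[Sn](CCCC)(CCCC)CCCC
Why: Pd-catalysed stannylation of a heteroaryl bromide with a distannane, which avoids organolithium reagents that could add to the pyrazine C=N bonds or deprotonate the methyl group; excess distannane limits homocoupling.

Step 6
Reactants: 8 2-bromo-6-iodoaniline; 9 tributyl(3-methylbut-2-en-1-yl)stannane
Product: 10 2-bromo-6-(3-methylbut-2-en-1-yl)aniline
Conditions: Pd(PPh3)4 (5 mol%), DMF, 80 °C
Reagents that add atoms: none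
Why: Stille coupling in which oxidative addition at C–I is much faster than at C–Br, and reductive elimination from the η3-prenyl palladium occurs at the unsubstituted terminus to give the linear prenyl group; the free NH2 is tolerated.

Step 7
Reactants: 10 2-bromo-6-(3-methylbut-2-en-1-yl)aniline; 11 propiolic acid
Product: 12 N-[2-bromo-6-(3-methylbut-2-en-1-yl)phenyl]prop-2-ynamide
Conditions: DCC (1.1 equiv), CH2Cl2, 0 °C to rt
Reagents that add atoms: none
Why: Carbodiimide-mediated amide formation; at 0 °C acylation of the aniline by the O-acylisourea should outrun conjugate addition to the ynoic acid, and the terminal alkyne is untouched.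

Step 8
Reactants: 12 N-[2-bromo-6-(3-methylbut-2-en-1-yl)phenyl]prop-2-ynamide; 7 2-(tert-butoxy)-5-methoxy-3-methyl-6-(tributylstannyl)pyrazine
Product: 14 (E)-3-{[6-(tert-butoxy)-3-methoxy-5-methylpyrazin-2-yl]methylidene}-7-(3-methylbut-2-en-1-yl)indolin-2-one, via alkenylpalladium(II) bromide 13 (not isolated)
Conditions: Pd2(dba)3 (2.5 mol%), XPhos (6 mol%), degassed 1,4-dioxane, 90 °C, 7 (1.3 equiv) added over 1 h; no base, no copper
Reagents that add atoms: none
Why: Pd(0) inserts into the C–Br bond of 12, rotation of the secondary amide brings the alkyne to the aryl–Pd bond, and syn-carbopalladation across the triple bond forms C3–C3a and closes the five-membered lactam ring in the 5-exo-dig mode (a 6-endo syn insertion would need a trans double bond in a six-membered ring), giving alkenylpalladium 13 with Pd on the exocyclic carbon. 13 has no β-hydrogen to eliminate, so it persists until Stille transmetalation with 7 and stereoretentive reductive elimination make the bond from the exocyclic carbon to pyrazine C6. The closest known reaction type is the Pd-catalysed cyclisation/anion-capture cascade (Heck carbocyclisation followed by Stille or Suzuki coupling) of 2-haloanilides of alkynoic acids to 3-alkylidene oxindoles. No stereocentre is formed, but the alkene geometry is fixed as E (pyrazinyl cis to C3a) by the syn insertion and the retentive coupling, which is what the face-selective hydrogenation in step 9 needs. The selectivity required is ring closure before direct aryl–pyrazinyl coupling; it should be secured because the intramolecular insertion is much faster than transmetalation of the hindered α-azinyl stannane, while base- and copper-free conditions leave the terminal C–H of 12 alone and the prenyl alkene and tert-butyl ether are inert.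

Step 9
Reactants: 14 (E)-3-{[6-(tert-butoxy)-3-methoxy-5-methylpyrazin-2-yl]methylidene}-7-(3-methylbut-2-en-1-yl)indolin-2-one
Product: 15 (S)-3-{[6-(tert-butoxy)-3-methoxy-5-methylpyrazin-2-yl]methyl}-7-(3-methylbut-2-en-1-yl)indolin-2-one
Conditions: [Rh(cod)Cl]2 (1 mol%), ferrocenyl bisphosphine–thiourea ligand (ZhaoPhos, 2.2 mol%), H2 (40 bar), CH2Cl2, 30 °C
Reagents that add atoms: none
Why: Rh-catalysed asymmetric hydrogenation of an exocyclic α-alkylidene lactam, in which the thiourea of the ligand hydrogen-bonds the lactam carbonyl and H2 is delivered to one face of the E-alkene so that C3 is created as (S) under ligand control; the unactivated prenyl alkene and the pyrazine are not reduced by this catalyst, and the neutral medium should not epimerise C3.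

Step 10
Reactants: 15 (S)-3-{[6-(tert-butoxy)-3-methoxy-5-methylpyrazin-2-yl]methyl}-7-(3-methylbut-2-en-1-yl)indolin-2-one
Product: 16 astepyrazinol B, (S)-5-methoxy-3-methyl-6-{[7-(3-methylbut-2-en-1-yl)-2-oxoindolin-3-yl]methyl}pyrazin-2(1H)-one
Conditions: TFA (10 equiv), CH2Cl2, 0 °C, 30 min; pH 7 phosphate buffer work-up
Reagents that add atoms: none
Why: Acidolysis of the tert-butyl lactim ether (N-protonation, loss of the tert-butyl cation as isobutene) releases the pyrazinone; the acidic, base-free medium does not enolise the oxindole, so C3 should be retained, and the short cold exposure spares the prenyl alkene.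

**Compound list**
1 | 5-bromo-3-methylpyrazin-2-amine | Cc1nc(Br)cnc1N | starting material
2 | 5-bromo-3-methylpyrazine-2-diazonium bromide | Cc1nc(Br)cnc1[N+]#N.[Br-] | intermediate (not isolated)
3 | 2,5-dibromo-3-methylpyrazine | Cc1nc(Br)cnc1Br | intermediate
4 | 2-bromo-5-methoxy-3-methylpyrazine | COc1cnc(Br)c(C)n1 | intermediate
5 | 2-(tert-butoxy)-5-methoxy-3-methylpyrazine | COc1cnc(OC(C)(C)C)c(C)n1 | intermediate
6 | 2-bromo-6-(tert-butoxy)-3-methoxy-5-methylpyrazine | COc1nc(C)c(OC(C)(C)C)nc1Br | intermediate
7 | 2-(tert-butoxy)-5-methoxy-3-methyl-6-(tributylstannyl)pyrazine | COc1nc(C)c(OC(C)(C)C)nc1[Sn](CCCC)(CCCC)CCCC | intermediate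
8 | 2-bromo-6-iodoaniline | Nc1c(Br)cccc1I | starting material
9 | tributyl(3-methylbut-2-en-1-yl)stannane | CC(C)=CC[Sn](CCCC)(CCCC)CCCC | starting material
10 | 2-bromo-6-(3-methylbut-2-en-1-yl)aniline | Nc1c(Br)cccc1CC=C(C)C | intermediate
11 | propiolic acid (prop-2-ynoic acid) | C#CC(=O)O | starting material
12 | N-[2-bromo-6-(3-methylbut-2-en-1-yl)phenyl]prop-2-ynamide | C#CC(=O)Nc1c(Br)cccc1CC=C(C)C | intermediate
13 | bromo{(E)-[7-(3-methylbut-2-en-1-yl)-2-oxoindolin-3-ylidene]methyl}palladium(II), phosphine ligand omitted | O=C1Nc2c(CC=C(C)C)cccc2/C1=C\[Pd]Br | intermediate (not isolated)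
14 | (E)-3-{[6-(tert-butoxy)-3-methoxy-5-methylpyrazin-2-yl]methylidene}-7-(3-methylbut-2-en-1-yl)indolin-2-one | O=C1Nc2c(CC=C(C)C)cccc2/C1=C\c1nc(OC(C)(C)C)c(C)nc1OC | intermediate
15 | (S)-3-{[6-(tert-butoxy)-3-methoxy-5-methylpyrazin-2-yl]methyl}-7-(3-methylbut-2-en-1-yl)indolin-2-one | COc1nc(C)c(OC(C)(C)C)nc1C[C@@H]1C(=O)Nc2c(CC=C(C)C)cccc21 | intermediate
16 | astepyrazinol B, (S)-5-methoxy-3-methyl-6-{[7-(3-methylbut-2-en-1-yl)-2-oxoindolin-3-yl]methyl}pyrazin-2(1H)-one | COc1nc(C)c(=O)[nH]c1C[C@@H]1C(=O)Nc2c(CC=C(C)C)cccc21 | target

**Step count and risks**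
Total: 10 steps. Longest linear sequence: 8 steps (steps 1–5, 8, 9, 10).

Step 8 (key cascade). The secondary anilide may cyclise too slowly because the cis-amide rotamer is poorly populated, or the terminal ynamide may oligomerise under Pd/phosphine at 90 °C, so that direct aryl–pyrazinyl coupling and decomposition outrun the cascade. The fallback makes the same exocyclic-carbon-to-C6 bond by a plain Stille coupling onto a preformed oxindole. It sets out from stannanes 7 and 9 and returns at 14. Purchased 7-bromoindolin-2-one F1 would be prenylated with 9 (Pd(PPh3)4, DMF, 100 °C) to 7-(3-methylbut-2-en-1-yl)indolin-2-one F2. Formylation with ethyl formate and NaOEt in EtOH would give 3-(hydroxymethylidene)-7-(3-methylbut-2-en-1-yl)indolin-2-one F3, and PhNTf2/Et3N in CH2Cl2 would convert this into [7-(3-methylbut-2-en-1-yl)-2-oxoindolin-3-ylidene]methyl trifluoromethanesulfonate F4. Stille coupling of F4 with 7 (Pd2(dba)3, AsPh3, NMP, 50 °C) should give 14, and the E-isomer would be collected after iodine-catalysed equilibration.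

Step 9 (asymmetric hydrogenation). Facial selectivity may be poor with the hindered, coordinating 2-alkenylpyrazine, or E/Z isomerisation of 14 under the conditions may erode the enantiomeric purity. The fallback sets out from 14 and returns at 15. Conjugate reduction with NaBH4 in THF–MeOH at 0 °C should give racemic 3-{[6-(tert-butoxy)-3-methoxy-5-methylpyrazin-2-yl]methyl}-7-(3-methylbut-2-en-1-yl)indolin-2-one F5 without touching the prenyl alkene. The enantiomers would be separated by preparative chiral SFC, and the (R)-enantiomer recycled by DBU-catalysed racemisation through the oxindole enolate.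

Step 4 (ring bromination). Ring substitution may be sluggish because only one alkoxy group is ortho to the C–H, and radical bromination of the C-methyl group may compete. The fallback sets out from 5 and returns at 7, bypassing 6 and step 5. Directed ortho-lithiation of 5 with LiTMP in THF at −78 °C, guided by the methoxy group and the ring nitrogen to the only ring C–H, should give [6-(tert-butoxy)-3-methoxy-5-methylpyrazin-2-yl]lithium F6, which would be quenched with Bu3SnCl to give 7.

**Further compounds**
F1 | step 8 | 7-bromoindolin-2-one (purchased) | O=C1Cc2cccc(Br)c2N1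
F2 | step 8 | 7-(3-methylbut-2-en-1-yl)indolin-2-one | O=C1Cc2cccc(CC=C(C)C)c2N1
F3 | step 8 | 3-(hydroxymethylidene)-7-(3-methylbut-2-en-1-yl)indolin-2-one | O=C1Nc2c(CC=C(C)C)cccc2C1=CO
F4 | step 8 | [7-(3-methylbut-2-en-1-yl)-2-oxoindolin-3-ylidene]methyl trifluoromethanesulfonate | O=C1Nc2c(CC=C(C)C)cccc2C1=COS(=O)(=O)C(F)(F)F
F5 | step 9 | rac-3-{[6-(tert-butoxy)-3-methoxy-5-methylpyrazin-2-yl]methyl}-7-(3-methylbut-2-en-1-yl)indolin-2-one | COc1nc(C)c(OC(C)(C)C)nc1CC1C(=O)Nc2c(CC=C(C)C)cccc21
F6 | step 4 | [6-(tert-butoxy)-3-methoxy-5-methylpyrazin-2-yl]lithium | COc1nc(C)c(OC(C)(C)C)nc1[Li]
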